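## Retrosynthetic overview

1. The target comes from one hydrogenolysis of a fully protected tetramer (16 O-benzyl groups, two C8–Br caps).
2. The protected tetramer comes from a [2+2] union: the lower-unit C4 of a catechin-(4α→6)-epicatechin dimer is joined to C8 of benzylated procyanidin B2.
3. The pivotal disconnection is the C4–O bond of that upper dimer, made by site-selective oxidative C4–H etherification at the dimer stage. The same C–H to C–O tactic arms each monomer electrophile.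
4. The dimers come from monomers: a C8-bromo-capped catechin C4-ether plus C8-bromo-epicatechin (Br forces attack through C6), and an epicatechin C4-ether plus benzylated epicatechin (C8 attack).
5. No ring is built. All four chroman rings and the C2/C3 stereocentres come intact from (+)-catechin and (−)-epicatechin. Order of assembly: lower dimer, upper dimer, C–O activation, union, deprotection.

Assumption: every transient C4 ether is drawn as the 4β isomer (OR anti to the 2-aryl group). This centre is lost on ionisation and does not affect the outcome.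

## Route

Step 1
Reactants: 1 (−)-epicatechin
Product: 2 5,7,3',4'-tetra-O-benzyl-(−)-epicatechin
Conditions: BnBr (4.4 equiv), K2CO3 (4.4 equiv), DMF, 0 °C to rt, Ar
Reagents that add atoms: benzyl bromide, BrCc1ccccc1
Why: Williamson ether synthesis; K2CO3 deprotonates only the four phenols, not the secondary 3-OH, and C2/C3 are untouched at or below rt.

Step 2
Reactants: 2 5,7,3',4'-tetra-O-benzyl-(−)-epicatechin
Product: 3 (2R,3R,4S)-4β-(2-ethoxyethoxy)-5,7,3',4'-tetra-O-benzylepicatechin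
Conditions: DDQ (2 equiv), EtOCH2CH2OH (10 equiv), CH2Cl2, rt
Reagents that add atoms: 2-ethoxyethanol, CCOCCO
Why: DDQ-mediated oxidative benzylic C–H etherification; hydride abstraction at C4 gives a 5,7,8a-trioxygenated benzylic cation that the alcohol traps anti to the 2-aryl and 3-OH groups, and this centre serves only as a leaving-group carrier.

Step 3
Reactants: 3 (2R,3R,4S)-4β-(2-ethoxyethoxy)-5,7,3',4'-tetra-O-benzylepicatechin; 2 5,7,3',4'-tetra-O-benzyl-(−)-epicatechin (4 equiv, excess recovered)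
Product: 4 5,7,3',4'-tetra-O-benzylepicatechin-(4β→8)-5,7,3',4'-tetra-O-benzylepicatechin (octa-O-benzyl procyanidin B2)
Conditions: TMSOTf (0.2 equiv), CH2Cl2, −78 °C
Reagents that add atoms: none
Why: Lewis-acid-catalysed Friedel–Crafts-type (SN1) interflavan coupling; the C4 cation of 3 is attacked by C8 of 2, its most nucleophilic and least hindered carbon, from the face anti to both 3-OH and 2-aryl, which sets C4 of unit C as 4β (3,4-trans), and excess 2 suppresses self-condensation of 3.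

Step 4
Reactants: 2 5,7,3',4'-tetra-O-benzyl-(−)-epicatechin
Product: 5 8-bromo-5,7,3',4'-tetra-O-benzyl-(−)-epicatechin
Conditions: NBS (1.0 equiv), CH2Cl2, −78 °C to rt
Reagents that add atoms: N-bromosuccinimide, O=C1CCC(=O)N1Br
Why: electrophilic aromatic bromination; C8 is the most nucleophilic ring position, so one equivalent of NBS caps it selectively and leaves C6 as the only free nucleophilic carbon.

Step 5
Reactants: 6 (+)-catechin
Product: 7 5,7,3',4'-tetra-O-benzyl-(+)-catechin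
Conditions: BnBr (4.4 equiv), K2CO3 (4.4 equiv), DMF, 0 °C to rt, Ar
Reagents that add atoms: benzyl bromide, BrCc1ccccc1
Why: Williamson ether synthesis on the four phenols only, as in step 1, with no change at C2 or C3.

Step 6
Reactants: 7 5,7,3',4'-tetra-O-benzyl-(+)-catechin
Product: 9 (2R,3S,4S)-8-bromo-4β-(2-ethoxyethoxy)-5,7,3',4'-tetra-O-benzylcatechin, via 8-bromo-5,7,3',4'-tetra-O-benzylcatechin 8 (not isolated)
Conditions: NBS (1.0 equiv), CH2Cl2, −78 to 0 °C; then DDQ (2 equiv), EtOCH2CH2OH (10 equiv), rt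
Reagents that add atoms: N-bromosuccinimide, O=C1CCC(=O)N1Br; 2-ethoxyethanol, CCOCCO
Why: electrophilic aromatic bromination at C8 followed in the same flask by DDQ-mediated oxidative benzylic C–H etherification at C4; NBS is fully consumed first and succinimide is inert to DDQ, so both stages run in CH2Cl2 without interference.

Step 7
Reactants: 9 (2R,3S,4S)-8-bromo-4β-(2-ethoxyethoxy)-5,7,3',4'-tetra-O-benzylcatechin; 5 8-bromo-5,7,3',4'-tetra-O-benzyl-(−)-epicatechin (2.5 equiv, excess recovered)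
Product: 10 8-bromo-5,7,3',4'-tetra-O-benzylcatechin-(4α→6)-8-bromo-5,7,3',4'-tetra-O-benzylepicatechin
Conditions: TMSOTf (0.3 equiv), 4 Å MS, CH2Cl2, −78 to −20 °C
Reagents that add atoms: none
Why: halo-capped Friedel–Crafts-type (SN1) interflavan coupling; the C8–Br on 9 blocks its self-condensation, the C8–Br on 5 leaves only C6 to attack, and attack anti to the 3-OH gives the all-equatorial 3,4-trans product, which sets C4 of unit A as 4α.

Step 8
Reactants: 10 8-bromo-5,7,3',4'-tetra-O-benzylcatechin-(4α→6)-8-bromo-5,7,3',4'-tetra-O-benzylepicatechin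
Product: 11 8-bromo-5,7,3',4'-tetra-O-benzylcatechin-(4α→6)-8-bromo-4β-(2-ethoxyethoxy)-5,7,3',4'-tetra-O-benzylepicatechin
Conditions: DDQ (1.5 equiv), EtOCH2CH2OH (20 equiv), 4 Å MS, CH2Cl2, 0 °C to rt
Reagents that add atoms: 2-ethoxyethanol, CCOCCO
Why: Proposed new method: site-selective quinone-mediated C4–H etherification of a 4→6-linked, doubly C8-bromo-capped biflavan; DDQ should abstract hydride only from the pseudo-axial C–H of the lower-unit C4 methylene, which is aligned with its trioxygenated arene, whereas the upper-unit C4–H is a tertiary diarylmethine buried between three benzyloxy groups and cannot become coplanar with either arene, and both rings carry the same deactivating Br so there is no electronic bias toward the upper unit; the cation is trapped by the alcohol to forge the C4–O bond that arms the dimer for the union, and the closest known reaction is the DDQ/alcohol C4–H alkoxylation of monomeric O-benzylated flavan-3-ols (steps 2 and 6).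

Step 9
Reactants: 11 8-bromo-5,7,3',4'-tetra-O-benzylcatechin-(4α→6)-8-bromo-4β-(2-ethoxyethoxy)-5,7,3',4'-tetra-O-benzylepicatechin; 4 octa-O-benzyl procyanidin B2 (2 equiv, excess recovered)
Product: 12 hexadeca-O-benzyl-8,8''-dibromo tetramer (Br at C8 of units A and B)
Conditions: TMSOTf (0.3 equiv), 4 Å MS, CH2Cl2, −78 to −40 °C
Reagents that add atoms: none
Why: Lewis-acid-catalysed Friedel–Crafts-type (SN1) [2+2] interflavan coupling; the unit-B cation cannot self-condense (both C8 positions capped) and is attacked by C8 of the upper unit of 4, its only unhindered nucleophilic carbon, anti to the 3-OH and 2-aryl of unit B, which sets C4 of unit B as 4β.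

Step 10
Reactants: 12 hexadeca-O-benzyl-8,8''-dibromo tetramer
Product: 13 CNP0228086.1
Conditions: H2 (1 atm), 20% Pd(OH)2/C, Et3N (2.2 equiv), THF/MeOH/H2O, rt; Sephadex LH-20
Reagents that add atoms: none
Why: catalytic hydrogenolysis of the sixteen benzyl ethers with concurrent hydrodebromination of both aryl bromides; Et3N traps HBr so the acid-labile interflavan bonds and all twelve stereocentres are untouched.

## Compound list

1 | (−)-epicatechin (2R,3R) | Oc1cc(O)c2c(c1)O[C@H](c1ccc(O)c(O)c1)[C@H](O)C2 | starting material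

2 | 5,7,3',4'-tetra-O-benzyl-(−)-epicatechin | c9ccccc9COc1cc(OCc9ccccc9)c2c(c1)O[C@H](c1ccc(OCc9ccccc9)c(OCc9ccccc9)c1)[C@H](O)C2 | intermediate

3 | (2R,3R,4S)-4β-(2-ethoxyethoxy)-5,7,3',4'-tetra-O-benzylepicatechin | c9ccccc9COc1cc(OCc9ccccc9)c2c(c1)O[C@H](c1ccc(OCc9ccccc9)c(OCc9ccccc9)c1)[C@H](O)[C@H]2OCCOCC | intermediate

4 | 5,7,3',4'-tetra-O-benzylepicatechin-(4β→8)-5,7,3',4'-tetra-O-benzylepicatechin (octa-O-benzyl procyanidin B2) | c9ccccc9COc1cc(OCc9ccccc9)c2c(c1)O[C@H](c1ccc(OCc9ccccc9)c(OCc9ccccc9)c1)[C@H](O)[C@H]2c1c(OCc9ccccc9)cc(OCc9ccccc9)c3c1O[C@H](c1ccc(OCc9ccccc9)c(OCc9ccccc9)c1)[C@H](O)C3 | intermediate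

5 | 8-bromo-5,7,3',4'-tetra-O-benzyl-(−)-epicatechin | c9ccccc9COc1cc(OCc9ccccc9)c2c(c1Br)O[C@H](c1ccc(OCc9ccccc9)c(OCc9ccccc9)c1)[C@H](O)C2 | intermediate

6 | (+)-catechin (2R,3S) | Oc1cc(O)c2c(c1)O[C@H](c1ccc(O)c(O)c1)[C@@H](O)C2 | starting material

7 | 5,7,3',4'-tetra-O-benzyl-(+)-catechin | c9ccccc9COc1cc(OCc9ccccc9)c2c(c1)O[C@H](c1ccc(OCc9ccccc9)c(OCc9ccccc9)c1)[C@@H](O)C2 | intermediate

8 | 8-bromo-5,7,3',4'-tetra-O-benzyl-(+)-catechin | c9ccccc9COc1cc(OCc9ccccc9)c2c(c1Br)O[C@H](c1ccc(OCc9ccccc9)c(OCc9ccccc9)c1)[C@@H](O)C2 | intermediate (not isolated)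

9 | (2R,3S,4S)-8-bromo-4β-(2-ethoxyethoxy)-5,7,3',4'-tetra-O-benzylcatechin | c9ccccc9COc1cc(OCc9ccccc9)c2c(c1Br)O[C@H](c1ccc(OCc9ccccc9)c(OCc9ccccc9)c1)[C@@H](O)[C@H]2OCCOCC | intermediate

10 | 8-bromo-5,7,3',4'-tetra-O-benzylcatechin-(4α→6)-8-bromo-5,7,3',4'-tetra-O-benzylepicatechin | c9ccccc9COc1cc(OCc9ccccc9)c2c(c1Br)O[C@H](c1ccc(OCc9ccccc9)c(OCc9ccccc9)c1)[C@@H](O)[C@@H]2c1c(OCc9ccccc9)c(Br)c2c(c1OCc9ccccc9)C[C@@H](O)[C@@H](c1ccc(OCc9ccccc9)c(OCc9ccccc9)c1)O2 | intermediate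

11 | 8-bromo-5,7,3',4'-tetra-O-benzylcatechin-(4α→6)-8-bromo-4β-(2-ethoxyethoxy)-5,7,3',4'-tetra-O-benzylepicatechin | c9ccccc9COc1cc(OCc9ccccc9)c2c(c1Br)O[C@H](c1ccc(OCc9ccccc9)c(OCc9ccccc9)c1)[C@@H](O)[C@@H]2c1c(OCc9ccccc9)c(Br)c2c(c1OCc9ccccc9)[C@H](OCCOCC)[C@@H](O)[C@@H](c1ccc(OCc9ccccc9)c(OCc9ccccc9)c1)O2 | intermediate

12 | hexadeca-O-benzyl-8,8''-dibromo tetramer | c9ccccc9COc1cc(OCc9ccccc9)c2c(c1Br)O[C@H](c1ccc(OCc9ccccc9)c(OCc9ccccc9)c1)[C@@H](O)[C@@H]2c1c(OCc9ccccc9)c(Br)c2c(c1OCc9ccccc9)[C@H](c1c(OCc9ccccc9)cc(OCc9ccccc9)c3c1O[C@H](c1ccc(OCc9ccccc9)c(OCc9ccccc9)c1)[C@H](O)[C@H]3c1c(OCc9ccccc9)cc(OCc9ccccc9)c3c1O[C@H](c1ccc(OCc9ccccc9)c(OCc9ccccc9)c1)[C@H](O)C3)[C@@H](O)[C@@H](c1ccc(OCc9ccccc9)c(OCc9ccccc9)c1)O2 | intermediate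

13 | target | Oc1cc(O)c2c(c1)O[C@H](c1ccc(O)c(O)c1)[C@@H](O)[C@@H]2c1c(O)cc2c(c1O)[C@H](c1c(O)cc(O)c3c1O[C@H](c1ccc(O)c(O)c1)[C@H](O)[C@H]3c1c(O)cc(O)c3c1O[C@H](c1ccc(O)c(O)c1)[C@H](O)C3)[C@@H](O)[C@@H](c1ccc(O)c(O)c1)O2 | target

## Step count and risks

Total steps: 10. Longest linear sequence: 6 (steps 5, 6, 7, 8, 9, 10 from (+)-catechin; equally 1, 4, 7, 8, 9, 10 from (−)-epicatechin).

The three steps most likely to fail:

**Step 7 (4α→6 coupling).** C6 of 5 is flanked by two benzyloxy groups and deactivated by Br, so the coupling may be slow, and the 4α/4β ratio of a catechin cation with a free 3-OH is not guaranteed. The fallback changes the stereocontrol element to neighbouring-group participation. It sets out from 7: acetylation (Ac2O, pyridine, DMAP) gives 3-O-acetyl-5,7,3',4'-tetra-O-benzylcatechin F1. One-pot NBS, then DDQ/2-ethoxyethanol, gives 3-O-acetyl-8-bromo-4β-(2-ethoxyethoxy)-5,7,3',4'-tetra-O-benzylcatechin F2. TMSOTf-mediated coupling with 5 proceeds through a persistent cis-fused C3/C4 acetoxonium ion that can only be opened from the α face, giving the 3-O-acetyl dimer F3. K2CO3 in MeOH/THF removes the acetate and the route is rejoined at 10.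

**Step 8 (proposed new C–H etherification).** The risks are oxidation at the upper-unit C4–H, over-oxidation to the C4 ketone, and low conversion of the brominated ring. The fallback uses known hard/soft orthogonal activation of C4–O versus C4–S leaving groups and avoids any oxidation of a dimer. It sets out from 5: DDQ/2-ethoxyethanol gives 8-bromo-4β-(2-ethoxyethoxy)-5,7,3',4'-tetra-O-benzylepicatechin F4. Exchange with 2,6-dimethylbenzenethiol and BF3·OEt2 gives 8-bromo-4β-(2,6-dimethylphenylthio)-5,7,3',4'-tetra-O-benzylepicatechin F5. Coupling of 9 with F5 (BF3·OEt2, −78 °C, thioether untouched, attack through C6) gives the 4α→6 dimer carrying the lower-unit 4β-arylthio group F6. Soft activation of F6 (I2, Ag2O, CH2Cl2) in the presence of 4 rejoins the route at 12.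

**Step 9 ([2+2] union).** The dimeric cation is hindered next to the C6-linked unit A, and the dimeric nucleophile cannot be used in large excess. The fallback replaces the convergent union by stepwise chain extension with small monomeric nucleophiles. It sets out from 11 (with 3 as a side input): 3 with 2,6-dimethylbenzenethiol and BF3·OEt2 gives 4β-(2,6-dimethylphenylthio)-5,7,3',4'-tetra-O-benzylepicatechin F7. Coupling of 11 with excess F7 (BF3·OEt2, −78 °C, C8 attack) gives the A–B–C trimer carrying a 4β-arylthio group on unit C F8. Soft activation of F8 (I2, Ag2O) with excess 2 rejoins the route at 12.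

## Further compounds

F1 | step 7 | 3-O-acetyl-5,7,3',4'-tetra-O-benzyl-(+)-catechin | c9ccccc9COc1cc(OCc9ccccc9)c2c(c1)O[C@H](c1ccc(OCc9ccccc9)c(OCc9ccccc9)c1)[C@@H](OC(C)=O)C2

F2 | step 7 | 3-O-acetyl-8-bromo-4β-(2-ethoxyethoxy)-5,7,3',4'-tetra-O-benzylcatechin | c9ccccc9COc1cc(OCc9ccccc9)c2c(c1Br)O[C@H](c1ccc(OCc9ccccc9)c(OCc9ccccc9)c1)[C@@H](OC(C)=O)[C@H]2OCCOCC

F3 | step 7 | 3-O-acetyl-8-bromo-5,7,3',4'-tetra-O-benzylcatechin-(4α→6)-8-bromo-5,7,3',4'-tetra-O-benzylepicatechin | c9ccccc9COc1cc(OCc9ccccc9)c2c(c1Br)O[C@H](c1ccc(OCc9ccccc9)c(OCc9ccccc9)c1)[C@@H](OC(C)=O)[C@@H]2c1c(OCc9ccccc9)c(Br)c2c(c1OCc9ccccc9)C[C@@H](O)[C@@H](c1ccc(OCc9ccccc9)c(OCc9ccccc9)c1)O2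

F4 | step 8 | 8-bromo-4β-(2-ethoxyethoxy)-5,7,3',4'-tetra-O-benzylepicatechin | c9ccccc9COc1cc(OCc9ccccc9)c2c(c1Br)O[C@H](c1ccc(OCc9ccccc9)c(OCc9ccccc9)c1)[C@H](O)[C@H]2OCCOCC

F5 | step 8 | 8-bromo-4β-(2,6-dimethylphenylthio)-5,7,3',4'-tetra-O-benzylepicatechin | c9ccccc9COc1cc(OCc9ccccc9)c2c(c1Br)O[C@H](c1ccc(OCc9ccccc9)c(OCc9ccccc9)c1)[C@H](O)[C@H]2Sc1c(C)cccc1C

F6 | step 8 | 8-bromo-5,7,3',4'-tetra-O-benzylcatechin-(4α→6)-8-bromo-4β-(2,6-dimethylphenylthio)-5,7,3',4'-tetra-O-benzylepicatechin | c9ccccc9COc1cc(OCc9ccccc9)c2c(c1Br)O[C@H](c1ccc(OCc9ccccc9)c(OCc9ccccc9)c1)[C@@H](O)[C@@H]2c1c(OCc9ccccc9)c(Br)c2c(c1OCc9ccccc9)[C@H](Sc1c(C)cccc1C)[C@@H](O)[C@@H](c1ccc(OCc9ccccc9)c(OCc9ccccc9)c1)O2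

F7 | step 9 | 4β-(2,6-dimethylphenylthio)-5,7,3',4'-tetra-O-benzylepicatechin | c9ccccc9COc1cc(OCc9ccccc9)c2c(c1)O[C@H](c1ccc(OCc9ccccc9)c(OCc9ccccc9)c1)[C@H](O)[C@H]2Sc1c(C)cccc1C

F8 | step 9 | 8-bromo-tetra-O-benzylcatechin-(4α→6)-8-bromo-tetra-O-benzylepicatechin-(4β→8)-4β-(2,6-dimethylphenylthio)-tetra-O-benzylepicatechin | c9ccccc9COc1cc(OCc9ccccc9)c2c(c1Br)O[C@H](c1ccc(OCc9ccccc9)c(OCc9ccccc9)c1)[C@@H](O)[C@@H]2c1c(OCc9ccccc9)c(Br)c2c(c1OCc9ccccc9)[C@H](c1c(OCc9ccccc9)cc(OCc9ccccc9)c3c1O[C@H](c1ccc(OCc9ccccc9)c(OCc9ccccc9)c1)[C@H](O)[C@H]3Sc1c(C)cccc1C)[C@@H](O)[C@@H](c1ccc(OCc9ccccc9)c(OCc9ccccc9)c1)O2
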